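**Retrosynthetic overview**

1. Numbering (guaiane): five-membered ring A = C1–C5 (C4 quaternary, C1 and C5 ring fusion). Seven-membered ring B = C1, C5–C10 (C6 = ring CH=, C7 = CH bearing C11(CH3)2OH, C10 = CHCH3). C1' = benzylic CH.
2. Enabling feature: in ring B the =CH C6 lies between the sp2 ring-fusion carbon C5 (neighbour of quaternary C4 of ring A) and C7–C11. C4–C5=C6 is the outcome of a [3,3] shift from a C4=C5–C6–O allyl system, and O–C6–C7–C11 is the outcome of a carbonyl-ene reaction. C6 is therefore planned as a formyl carbon and C7=C11 as a prenyl alkene.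
3. Disconnections: aryl CHO and OH groups (late double lithiation/formylation, then demethylation); isobutyl group from the Claisen aldehyde (Wittig, H2); C4–C1' by O-vinylation/Claisen rearrangement of allylic alcohol 8; C6–C7 by intramolecular carbonyl-ene reaction of enal 6.
4. Enal 6 comes from (R)-citronellal (C10 and the prenyl end), methyl vinyl ketone (C2–C4 and the C4 methyl) and one Wittig carbon (C6). An organocatalytic Michael addition sets C1 and an aldol condensation closes ring A.
5. Ring order: A (step 3), then B (step 4). The arene is brought in intact (step 7). The C6 oxygen is a temporary handle: it leaves C6 in step 7 and leaves the molecule in step 8.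

Key step: step 4

Remark: "upper face" means the face of the bicycle that carries H-1. Compounds 1, 2 and 9 and all reagents are taken as commercial.

**Step 1**
Reactants: 1 (R)-citronellal; 2 methyl vinyl ketone
Product: 3 (2R)-2-[(2R)-6-methylhept-5-en-2-yl]-5-oxohexanal
Conditions: (R)-2-[methoxy(diphenyl)methyl]pyrrolidine (5 mol %), ethyl 3,4-dihydroxybenzoate (20 mol %), neat, 4 °C
Reagents that add atoms: none
Why: Enamine-catalysed asymmetric Michael addition: in the (E)-enamine of 1 the CPh2OMe group of the (R)-pyrrolidine covers one face, so 2 (activated by the catechol through hydrogen bonds) adds to the other face and sets C1 as R under catalyst control, while C10 (R) is carried in from 1.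

**Step 2**
Reactants: 3 (2R)-2-[(2R)-6-methylhept-5-en-2-yl]-5-oxohexanal
Product: 4 (5R,6R)-5-(2-methoxyethenyl)-6,10-dimethylundec-9-en-2-one (E/Z mixture at the enol ether)
Conditions: Ph3P(CH2OMe)Cl (1.1 equiv), KN(SiMe3)2 (1.05 equiv), THF, −78 °C; then 3, −78 → −30 °C
Reagents that add atoms: (methoxymethyl)triphenylphosphonium chloride, COC[P+](c1ccccc1)(c1ccccc1)c1ccccc1.[Cl-]
Why: Wittig reaction: the non-stabilised ylide consumes the aldehyde at −78 °C far faster than the methyl ketone, the preformed ylide and the short cold contact keep the α-stereocentre C1 from enolising, and the E/Z mixture is of no consequence.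

**Step 3**
Reactants: 4 (5R,6R)-5-(2-methoxyethenyl)-6,10-dimethylundec-9-en-2-one
Product: 6 (5R)-2-methyl-5-[(2R)-6-methylhept-5-en-2-yl]cyclopent-1-ene-1-carbaldehyde, via keto aldehyde 5 (not isolated)
Conditions: 1 M HCl, THF, 0 °C → rt; then piperidine (0.3 equiv), AcOH (0.3 equiv), toluene, 80 °C, removal of water
Reagents that add atoms: water, O
Why: Acid hydrolysis of the enol ether followed by an amine/acid-catalysed intramolecular aldol condensation: the enamine of the aldehyde (C5) attacks the methyl ketone (C4) in a 5-exo-trig closure and water is lost to give the conjugated enal, the mode known for 3-substituted 6-oxoheptanals, and C1 is no longer α to a carbonyl group so it cannot epimerise.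

**Step 4**
Reactants: 6 (5R)-2-methyl-5-[(2R)-6-methylhept-5-en-2-yl]cyclopent-1-ene-1-carbaldehyde
Product: 7 (4R,5S,8R,8aR)-3,8-dimethyl-5-(prop-1-en-2-yl)-1,2,4,5,6,7,8,8a-octahydroazulen-4-ol (guaia-4,11-dien-6-ol; OH, isopropenyl group and H-1 on the upper face)
Conditions: Me2AlCl (1.5 equiv), CH2Cl2 (0.01 M), −78 → −20 °C; aq. potassium sodium tartrate
Reagents that add atoms: none
Why: Me2AlCl binds the formyl oxygen of the s-trans enal, and the CH terminus C7 of the prenyl group attacks C6 while a methyl hydrogen of the C(CH3)2 terminus passes to oxygen through a six-membered array; this is an intramolecular Lewis-acid carbonyl-ene (Prins-type) reaction, the ring homologue of the citronellal-to-isopulegol closure and a reaction type known for cyclopentenecarbaldehydes that carry a trisubstituted alkene in the side chain. Ring B (C1, C5, C6, C7, C8, C9, C10) closes in the 7-exo-trig mode with respect to C7=C11, and C11 stays outside the ring as the isopropenyl carbon, ready for hydration. C6 is controlled as follows: the tether starts at C10, which lies on the lower face of the planar enal because H-1 is on the upper face, so C7 can reach only the lower face of the formyl carbon, and since the s-trans rotamer (oxygen towards C1, hydrogen towards the C4 methyl group) avoids the O/CH3 clash, the oxygen ends up on the upper face (6R). C7 is controlled as follows: of the two staggered arrangements about the forming bond, only the one with C11 turned away from the bicycle and gauche to oxygen allows the hydrogen transfer and avoids the C4 methyl group, which puts the isopropenyl group on the upper face, cis to H-1 as in the target. The step needs 1,2- over 1,4-attack and ene over free-cation chemistry; the first is secured by the fully substituted β-carbon C4, the second by Me2AlCl, which removes the transferred proton as methane so that neither the allylic alcohol formed nor the alkenes meet acid. In one operation the monocyclic enal thus becomes the hydroazulene with two new stereocentres, the C11 unit in place and an upper-face oxygen at C6 that later relays its configuration to C4 and C1'.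

**Step 5**
Reactants: 7 guaia-4,11-dien-6-ol
Product: 8 (4R,5R,8R,8aR)-5-(2-hydroxypropan-2-yl)-3,8-dimethyl-1,2,4,5,6,7,8,8a-octahydroazulen-4-ol
Conditions: Co(acac)2 (20 mol %), PhSiH3 (2 equiv), O2 (1 atm), THF, rt
Reagents that add atoms: dioxygen, O=O
Why: Mukaiyama hydration (hydrogen-atom transfer from a cobalt hydride, capture of the tertiary radical by O2, reduction by the silane): the 1,1-disubstituted isopropenyl group reacts much faster than the tetrasubstituted C4=C5 alkene and gives the Markovnikov tertiary alcohol at C11, and no stereocentre is formed or touched.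

**Step 6**
Reactants: 9 2,4,6-trimethoxybenzaldehyde
Product: 10 2-[(E)-2-iodoethenyl]-1,3,5-trimethoxybenzene
Conditions: CrCl2 (6 equiv), CHI3 (2 equiv), THF, 0 °C → rt
Reagents that add atoms: iodoform, IC(I)I
Why: Takai olefination: the geminal dichromium reagent made from CHI3 adds to the aldehyde and elimination gives the (E)-vinyl iodide, the E selectivity being highest for aryl aldehydes.

**Step 7**
Reactants: 8 diol; 10 (E)-vinyl iodide
Product: 12 (2S)-2-[(1R,3aR,4R,7R)-7-(2-hydroxypropan-2-yl)-1,4-dimethyl-1,2,3,3a,4,5,6,7-octahydroazulen-1-yl]-2-(2,4,6-trimethoxyphenyl)acetaldehyde, via allyl vinyl ether 11 (not isolated)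
Conditions: CuI (10 mol %), 3,4,7,8-tetramethyl-1,10-phenanthroline (20 mol %), Cs2CO3 (1.5 equiv), o-xylene, 120 °C
Reagents that add atoms: none
Why: Copper-catalysed C–O cross-coupling of a vinyl iodide with an allylic alcohol followed in the same flask by Claisen rearrangement: only the secondary C6 hydroxyl is vinylated (the tertiary one is inert) with retention of the E geometry, the [3,3] shift is suprafacial so that the carbon chain leaves the upper-face C6–O bond and arrives on the upper face of C4 (quaternary centre 4R, alkene moved to C5=C6), and the chair array with the aryl group of the E enol ether pseudo-equatorial and turned away from the bicycle sets C1' as S.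

**Step 8**
Reactants: 12 α-aryl aldehyde
Product: 13 2-[(1R,3aR,4R,7R)-1,4-dimethyl-1-[(1S)-3-methyl-1-(2,4,6-trimethoxyphenyl)but-2-en-1-yl]-1,2,3,3a,4,5,6,7-octahydroazulen-7-yl]propan-2-ol
Conditions: Ph3P(CHMe2)I (2.5 equiv), n-BuLi (2.4 equiv), THF, 0 °C; then 12, −78 → 0 °C
Reagents that add atoms: isopropyltriphenylphosphonium iodide, CC(C)[P+](c1ccccc1)(c1ccccc1)c1ccccc1.[I-]
Why: Wittig reaction with the non-stabilised isopropylidene ylide (in excess, since the tertiary hydroxyl takes up one equivalent): addition at −78 °C should outrun enolisation of the aldehyde, whose α-hydrogen is hard to align because of the flanking quaternary carbon and the di-ortho-substituted arene, so C1' is kept.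

**Step 9**
Reactants: 13 side-chain alkene
Product: 14 2-[(1R,3aR,4R,7R)-1,4-dimethyl-1-[(1S)-3-methyl-1-(2,4,6-trimethoxyphenyl)butyl]-1,2,3,3a,4,5,6,7-octahydroazulen-7-yl]propan-2-ol
Conditions: H2 (1 atm), PtO2 (5 mol %), EtOAc, rt, stopped after one equivalent of H2
Reagents that add atoms: none
Why: Heterogeneous hydrogenation: the side-chain alkene offers an open C(CH3)2 terminus to the catalyst surface whereas C5=C6 is buried between quaternary C4 and the C7–C(CH3)2OH group, so hydrogen should be taken up at the side chain only, and no stereocentre is formed.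

**Step 10**
Reactants: 14 trimethoxyarene
Product: 16 2,4,6-trimethoxy-5-{(1S)-1-[(1R,3aR,4R,7R)-7-(2-hydroxypropan-2-yl)-1,4-dimethyl-1,2,3,3a,4,5,6,7-octahydroazulen-1-yl]-3-methylbutyl}benzene-1,3-dicarbaldehyde, via lithium amino alkoxide 15 (not isolated)
Conditions: n-BuLi (2.3 equiv), TMEDA, THF, 0 °C; DMF (1.1 equiv), −78 → 0 °C; n-BuLi (1.5 equiv), 0 °C; DMF (3 equiv), −78 °C → rt; H2O
Reagents that add atoms: N,N-dimethylformamide, CN(C)C=O
Why: Directed ortho-metalation/formylation run twice in one flask: each free ring position lies between two methoxy groups and is lithiated readily, the first DMF adduct persists as the lithium α-amino alkoxide 15 and so masks the first formyl group during the second lithiation, both adducts collapse to aldehydes on quenching, and the tertiary alcohol rides along as its lithium alkoxide.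

**Step 11**
Reactants: 16 dialdehyde trimethyl ether
Product: 17 2,4,6-trihydroxy-5-{(1S)-1-[(1R,3aR,4R,7R)-7-(2-hydroxypropan-2-yl)-1,4-dimethyl-1,2,3,3a,4,5,6,7-octahydroazulen-1-yl]-3-methylbutyl}benzene-1,3-dicarbaldehyde (target)
Conditions: NaSEt (10 equiv), DMF, 100 °C; then 1 M HCl, 0 °C
Reagents that add atoms: none
Why: Nucleophilic (SN2) O-demethylation by thiolate: all three methoxy groups are twisted out of the ring plane and release phenoxides stabilised by ortho/para formyl groups, while the non-enolisable aldehydes, the alkene and the tertiary alcohol are inert to the soft nucleophile, and no stereocentre is affected.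

**Compound list**

1 | (R)-citronellal | C[C@H](CCC=C(C)C)CC=O | starting material
2 | methyl vinyl ketone | CC(=O)C=C | starting material
3 | (2R)-2-[(2R)-6-methylhept-5-en-2-yl]-5-oxohexanal | CC(=O)CC[C@@H](C=O)[C@H](C)CCC=C(C)C | intermediate
4 | (5R,6R)-5-(2-methoxyethenyl)-6,10-dimethylundec-9-en-2-one (E/Z mixture) | CC(=O)CC[C@@H](C=COC)[C@H](C)CCC=C(C)C | intermediate
5 | (3S)-3-[(2R)-6-methylhept-5-en-2-yl]-6-oxoheptanal | CC(=O)CC[C@@H](CC=O)[C@H](C)CCC=C(C)C | intermediate
6 | (5R)-2-methyl-5-[(2R)-6-methylhept-5-en-2-yl]cyclopent-1-ene-1-carbaldehyde | O=CC1=C(C)CC[C@@H]1[C@H](C)CCC=C(C)C | intermediate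
7 | (4R,5S,8R,8aR)-3,8-dimethyl-5-(prop-1-en-2-yl)-1,2,4,5,6,7,8,8a-octahydroazulen-4-ol | CC1=C2[C@H](O)[C@H](C(C)=C)CC[C@@H](C)[C@H]2CC1 | intermediate
8 | (4R,5R,8R,8aR)-5-(2-hydroxypropan-2-yl)-3,8-dimethyl-1,2,4,5,6,7,8,8a-octahydroazulen-4-ol | CC1=C2[C@H](O)[C@H](C(C)(C)O)CC[C@@H](C)[C@H]2CC1 | intermediate
9 | 2,4,6-trimethoxybenzaldehyde | COc1cc(OC)c(C=O)c(OC)c1 | starting material
10 | 2-[(E)-2-iodoethenyl]-1,3,5-trimethoxybenzene | COc1cc(OC)c(/C=C/I)c(OC)c1 | intermediate
11 | 2-[(4R,5R,8R,8aR)-3,8-dimethyl-4-{[(E)-2-(2,4,6-trimethoxyphenyl)ethenyl]oxy}-1,2,4,5,6,7,8,8a-octahydroazulen-5-yl]propan-2-ol | CC1=C2[C@H](O/C=C/c3c(OC)cc(OC)cc3OC)[C@H](C(C)(C)O)CC[C@@H](C)[C@H]2CC1 | intermediate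
12 | (2S)-2-[(1R,3aR,4R,7R)-7-(2-hydroxypropan-2-yl)-1,4-dimethyl-1,2,3,3a,4,5,6,7-octahydroazulen-1-yl]-2-(2,4,6-trimethoxyphenyl)acetaldehyde | O=C[C@H](c1c(OC)cc(OC)cc1OC)[C@@]1(C)CC[C@H]2C1=C[C@H](C(C)(C)O)CC[C@H]2C | intermediate
13 | 2-[(1R,3aR,4R,7R)-1,4-dimethyl-1-[(1S)-3-methyl-1-(2,4,6-trimethoxyphenyl)but-2-en-1-yl]-1,2,3,3a,4,5,6,7-octahydroazulen-7-yl]propan-2-ol | CC(C)=C[C@H](c1c(OC)cc(OC)cc1OC)[C@@]1(C)CC[C@H]2C1=C[C@H](C(C)(C)O)CC[C@H]2C | intermediate
14 | 2-[(1R,3aR,4R,7R)-1,4-dimethyl-1-[(1S)-3-methyl-1-(2,4,6-trimethoxyphenyl)butyl]-1,2,3,3a,4,5,6,7-octahydroazulen-7-yl]propan-2-ol | CC(C)C[C@H](c1c(OC)cc(OC)cc1OC)[C@@]1(C)CC[C@H]2C1=C[C@H](C(C)(C)O)CC[C@H]2C | intermediate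
15 | dilithium salt: lithium α-(dimethylamino)benzyl alkoxide at the first formylated ring position of 14, tertiary alcohol as lithium alkoxide | CC(C)C[C@H](c1c(OC)cc(OC)c(C(O[Li])N(C)C)c1OC)[C@@]1(C)CC[C@H]2C1=C[C@H](C(C)(C)O[Li])CC[C@H]2C | intermediate
16 | 2,4,6-trimethoxy-5-{(1S)-1-[(1R,3aR,4R,7R)-7-(2-hydroxypropan-2-yl)-1,4-dimethyl-1,2,3,3a,4,5,6,7-octahydroazulen-1-yl]-3-methylbutyl}benzene-1,3-dicarbaldehyde | CC(C)C[C@H](c1c(OC)c(C=O)c(OC)c(C=O)c1OC)[C@@]1(C)CC[C@H]2C1=C[C@H](C(C)(C)O)CC[C@H]2C | intermediate
17 | 2,4,6-trihydroxy-5-{(1S)-1-[(1R,3aR,4R,7R)-7-(2-hydroxypropan-2-yl)-1,4-dimethyl-1,2,3,3a,4,5,6,7-octahydroazulen-1-yl]-3-methylbutyl}benzene-1,3-dicarbaldehyde | CC(C)C[C@H](c1c(O)c(C=O)c(O)c(C=O)c1O)[C@@]1(C)CC[C@H]2C1=C[C@H](C(C)(C)O)CC[C@H]2C | target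

Total step count: 11. Longest linear sequence: 10 steps (steps 1–5 and 7–11).

**Steps most likely to fail**

**Step 4.** Closure of the seven-membered ring may be slower than Lewis-acid-induced isomerisation or oligomerisation of the prenyl group, or the allylic oxygen function just formed may ionise.

**Step 7.** O-Vinylation of the hindered secondary carbinol may be slow, and the α-aryl aldehyde may epimerise at C1' under carbonate at 120 °C.
- The fallback sets out from 8 and comes back at 12, and uses an Ireland–Claisen rearrangement, whose carboxylate product cannot epimerise.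
- Purchased (2,4,6-trimethoxyphenyl)acetic acid F1 is esterified with the secondary hydroxyl of 8 (EDC, DMAP) to the allylic ester F2.
- KN(SiMe3)2 and Me3SiCl (THF, −78 °C) should give the (Z)-silyl ketene acetal F3, with the aryl group cis to OSiMe3 and the tertiary alcohol silylated in passing.
- Warming takes F3 through the same chair, upper-face [3,3] shift, and acidic work-up gives the carboxylic acid F4.
- LiAlH4 should give the primary alcohol F5, and Dess–Martin periodinane oxidises only the primary hydroxyl to 12.

**Step 8.** Enolisation of the crowded aldehyde by the basic ylide may cause loss of C1' integrity or low conversion. The selectivity of the hydrogenation that follows is a further concern.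
- The fallback sets out from 12 and comes back at 14, bypassing 13.
- The weakly basic organocerium reagent from i-PrMgCl and CeCl3 (THF, −78 °C) adds to 12 to give the secondary alcohol F6 as a carbinol epimer mixture that is of no consequence.
- 1,1'-Thiocarbonyldiimidazole acylates only the secondary hydroxyl to the imidazolyl thionocarbamate F7.
- Barton–McCombie deoxygenation (Bu3SnH, AIBN, toluene, 90 °C) should then give 14 without any hydrogenation.

**Further compounds**

F1 | step 7 | (2,4,6-trimethoxyphenyl)acetic acid | COc1cc(OC)c(CC(=O)O)c(OC)c1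
F2 | step 7 | (4R,5R,8R,8aR)-5-(2-hydroxypropan-2-yl)-3,8-dimethyl-1,2,4,5,6,7,8,8a-octahydroazulen-4-yl (2,4,6-trimethoxyphenyl)acetate | CC1=C2[C@H](OC(=O)Cc3c(OC)cc(OC)cc3OC)[C@H](C(C)(C)O)CC[C@@H](C)[C@H]2CC1
F3 | step 7 | (Z)-trimethylsilyl ketene acetal of F2, tertiary alcohol as trimethylsilyl ether | CC1=C2[C@H](O/C(O[Si](C)(C)C)=C/c3c(OC)cc(OC)cc3OC)[C@H](C(C)(C)O[Si](C)(C)C)CC[C@@H](C)[C@H]2CC1
F4 | step 7 | (2S)-2-[(1R,3aR,4R,7R)-7-(2-hydroxypropan-2-yl)-1,4-dimethyl-1,2,3,3a,4,5,6,7-octahydroazulen-1-yl]-2-(2,4,6-trimethoxyphenyl)acetic acid | OC(=O)[C@H](c1c(OC)cc(OC)cc1OC)[C@@]1(C)CC[C@H]2C1=C[C@H](C(C)(C)O)CC[C@H]2C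
F5 | step 7 | primary alcohol obtained by reduction of F4 (CH2OH in place of CO2H) | OC[C@H](c1c(OC)cc(OC)cc1OC)[C@@]1(C)CC[C@H]2C1=C[C@H](C(C)(C)O)CC[C@H]2C
F6 | step 8 | isopropyl carbinol from 12 (CH(OH)CH(CH3)2 in place of CHO, carbinol epimers) | CC(C)C(O)[C@H](c1c(OC)cc(OC)cc1OC)[C@@]1(C)CC[C@H]2C1=C[C@H](C(C)(C)O)CC[C@H]2C
F7 | step 8 | O-(imidazol-1-ylthiocarbonyl) derivative of F6 at the secondary hydroxyl | CC(C)C(OC(=S)n1ccnc1)[C@H](c1c(OC)cc(OC)cc1OC)[C@@]1(C)CC[C@H]2C1=C[C@H](C(C)(C)O)CC[C@H]2C
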